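The numbers are assumed; the result is computed.

Two neighbours of this flask differ from it in the charge of solid substrate, 0.17 M and 0.025 M, so I want a quantity that carries the ring yield from one charge to the next.

solid substrate 0.10 M; time 6.0 d

    starting material → ring (k1 = 0.22 /h)
    starting material + starting material ⇌ open dimer (K2 = 9.8 /M, k2 = 1.0 /M/h)
    solid substrate ⇌ starting material, rate k3*(cs3 - [starting material]) while solid is left; crystals form when [starting material] > cs3 (cs3 = 39 mM, k3 = 0.15 /h)
    starting material + ring → side product (k4 = 3.5 /M/h)

- at 6.0 d, what has stopped the reaction, if anything has (for what has run out or reacted, a solid counts together with what of it has only dissolved) (forward and back rates have come level / it is still moving / all of the solid substrate has reacted)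
- part of the solid substrate that has turned into other species by 6.0 d (what has only dissolved does not count)
- how much ring there is at 6.0 d, in percent of the solid substrate charged
- how much side product there is at 6.0 d, in percent of the solid substrate charged

- in percentages every species weighs as the solid substrate in it: one open dimer or side product counts as two
- for a step with 2 of a species take k times the square, and two of it per event
- as a solid, counted per litre of solution: solid substrate
- at the start none of the solid substrate is in solution
- what has only dissolved of solid substrate counts as not reacted
- the reaction counts as stopped when no species that holds the solid substrate changes by six tenths of a point or more over the second half of the time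
- run time (flask): 6.0 d

1. I start with the ring-forming step by itself. The half-life of starting material by this step is 3.15 h, and the time asked holds 45.7 such half-lives, so my ring yield stands at 100 percent.

2. Now I add the side reaction of starting material with ring. Both steps are first order in [starting material], so their ratio at any moment depends on [ring]. Starting material goes equally fast both ways where [ring] equals the ratio of the constants, 0.22 /h over 3.5 /M/h, which is 62.9 mM. I call this the ring ceiling, a selectivity factor with the unit of a concentration.

I count exposure n as the lifetimes of ring against the side reaction that have passed. Then [ring] = ceiling × (1 − exp(−n)). The balance, with side product counted double, gives 2n − 1 + exp(−n) = charge/ceiling.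

Here charge/ceiling is 1.59, so n is 1.14. The ring yield drops to 42.7%, and side product takes 57.3%.

3. Next I add dissolving. With dissolving set against the ring-forming step, I reckon [starting material] near 15.8 mM, below the solubility 39 mM, so no crystals form. The feed of 3.48 mM/h empties the charge in about 28.7 h, and the time asked is 5.01 such spans. This changes the clock, and my yield stays.

4. Last I add the open dimer. Its lifetime against falling back is 9.80 h, and the time left after the feed ends holds 11.8 lifetimes, so I reckon it has given its starting material back and my yield stays again. I commit to full conversion.

5. The forecast agrees with me: all of the solid substrate has reacted, conversion 100%, ring 42.7%, side product 57.3%. Its ground for the route-independent balance is "This makes the result independent of path".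

6. The flask gives: all of the solid substrate has reacted, conversion >99.9%, ring 42.6%, side product 57.4%.

In the flask, 60% of the dissolving is done by 0.600 d, with 40.4% still solid substrate, and by 3.00 d ring holds 42.6% and side product 57.3%. At 0.498 d starting material goes to ring 2.7 times as fast as to side product, and that ratio against the ceiling reads as [ring] of 23.3 mM. With the time held, the side product of this flask has moved by 5 points at charges of 0.0809 M and 0.124 M. The charge of the neighbour at 0.17 M is 2.70 ceilings, so n is 1.77 and I reckon 30.7% ring; that flask holds 30.7%.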